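The numbers in the tables were generated by integration with constants of no real substance; scatter was added.

Substrate leaves these flasks by two routes, and at first the uncatalysed one wins by far: after 1.00 h the birch run shows 47.0% homo dimer against 4.1% target. Two substrates pair to the homo dimer without help, while the catalyst cycle takes substrate and reagent and releases target.

in all of them: free catalyst 0.5 mol%
- birch: substrate 10 mM; reagent 0.70 equiv; run made earlier
- larch: substrate 10 mM; reagent 0.47 equiv; run made earlier
- maple: substrate 10 mM; reagent 1 equiv; run made earlier
- north-west: substrate 10 mM; reagent 0.700 equiv (in portions, 3, over 2.5 h); first portion at the start, last at 2.5 h; time 12 h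
- south-east: substrate 10 mM (fed, over 2.5 h); reagent 0.700 equiv; all else is in the flask from the start; the feed brings no volume worth counting; time 12 h
- east: substrate 10 mM; reagent 0.700 equiv (fed, over 2.5 h); all else is in the flask from the start; the feed brings no volume worth counting; time 12 h
- west: substrate 10 mM; reagent 0.700 equiv (fed, over 15 min); all else is in the flask from the start; the feed brings no volume worth counting; time 12 h
- south: substrate 10 mM; reagent 0.700 equiv; everything together at the start; time 12 h

- birch (time / h: target / %, homo dimer / %, substrate / %): 1.00: 4.1, 47.0, 51.9; 2.00: 8.4, 60.0, 30.4; 5.00: 18.4, 71.4, 11.4; 12.0: 29.4, 73.8, 0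
- larch (time / h: target / %, homo dimer / %, substrate / %): 1.50: 5.8, 56.3, 37.7; 4.00: 14.4, 70.9, 12.8; 8.00: 23.9, 73.5, 1.1; 12.0: 26.6, 72.5, 0.5
- maple (time / h: target / %, homo dimer / %, substrate / %): 3.00: 10.8, 67.7, 21.2; 6.00: 21.5, 72.4, 6.8; 10.0: 28.3, 71.4, 1.9; 12.0: 27.8, 72.5, 0

(standard deviation of a reading: 1 percentage point)

- which flask leads in share of target in target plus homo dimer ("all alike" within 1.5 percentage points) (north-west / south-east / east / west / south / all alike)
- share of target in target plus homo dimer at the end, north-west
- share of target in target plus homo dimer at the end, south-east
- share of target in target plus homo dimer at the end, east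
- share of target in target plus homo dimer at the end, west
- share of target in target plus homo dimer at the end, south

Take c as a fraction of the substrate charged. Pairing means that the reciprocal of c_substrate climbs steadily with time, so the first birch reading gives a dimer constant a of 0.927 h⁻¹. The target grows steadily at a rate v, which birch reads as 0.0368 h⁻¹. Larch and maple read 0.0360 h⁻¹ and 0.0360 h⁻¹, so reagent between 0.47 equiv and 1 equiv leaves the rate unmoved. Dividing one rate by the other removes time, and what remains is a ratio that moves with the substrate level:

r_dimer / r_target = (a / v) × c_substrate × c_substrate = (c_substrate / c*) squared

Here c* is the crossover level, at this charge and catalyst loading: the substrate level at which both routes take substrate equally fast 19.9%. Above it dimer wins, and below it target wins.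

Birch ended at a read share of 28.5%, and we expect that share from north-west, east, west and south, each of which has its substrate at the full charge from the start. South-east differs: its substrate comes in over 2.5 h. Target is a clock, v × time, so a flask gains v × delay over a batch by reaching a given level late. A batch reaches level c after

t_batch = (c_charge / c − 1) / a

Under the feed we reckon the level to climb toward the point where pairing equals feeding, 65.7%. Taking that level at the end of the feed, our estimated gain is 7.1 percentage points, and our high estimate for south-east is 35.6%.

The forecast, which is lower than our high estimate, names south-east: 34% there, against 27.8%, 27.5%, 27.7% and 27.8% for north-west, east, west and south. Its grounds: “Feeding reagent changes nothing”, while feeding substrate keeps the substrate level lower.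

The flasks give 32.9% for south-east, and 27.1%, 26.7%, 27.2% and 27.3% for the others, so south-east leads and the forecast stands.

    reagent + catalyst intermediate A → catalyst intermediate B (k = 87000 M⁻¹ h⁻¹)
    catalyst intermediate B → free catalyst + target (k = 7.90 h⁻¹)
    substrate + free catalyst → catalyst intermediate A (k = 36000 M⁻¹ h⁻¹)
    2 substrate → homo dimer (k = 47.0 M⁻¹ h⁻¹)

South-east held 55.8% substrate at 2.50 h, a level our batch clock reaches after 0.855 h. That delay is worth 6.1 points, and the computed lead over south is 5.6 points.

A neighbour flask is east with 0.85 mol% free catalyst. If v follows the catalyst, c* grows by a factor of 1.30, and with the charge above c* we let the share grow with it, to 34.9%. The computed flask gives 33.5%.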